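Follow one curve: the complex with two exchanged in spring, in fractions of the starting complex charged.

all flasks: starting complex 10 mM

| charge | incoming ligand | remark | time |
|---|---|---|---|
| eta | 6 mM | run made earlier |  |
| epsilon | 18 mM | run made earlier |  |
| spring | 5.00 mM |  | 80 min |
| autumn | 15.0 mM |  | 80 min |

| run | time / min | complex with two exchanged / % | complex with three exchanged / % |
|---|---|---|---|
| eta | 8.00 | 6.4 | 0 |
| eta | 20.0 | 6.4 | 1.2 |
| eta | 40.0 | 2.3 | 0 |
| eta | 60.0 | 0.5 | 0.6 |
| eta | 80.0 | 0.8 | 0 |
| epsilon | 8.00 | 27.3 | 6.1 |
| epsilon | 20.0 | 30.0 | 2.8 |
| epsilon | 40.0 | 26.8 | 1.0 |
| epsilon | 60.0 | 25.8 | 0.7 |
| epsilon | 80.0 | 24.0 | 0 |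

(each reading ± 0.5 percentage points)

- which of these holds the largest part of the starting complex at the end of spring (starting complex / complex with one exchanged / complex with two exchanged / complex with three exchanged)
- which of these holds the largest part of the starting complex at the end of autumn (starting complex / complex with one exchanged / complex with two exchanged / complex with three exchanged)
- how much complex with two exchanged is there at the end of spring, in percent of the starting complex charged

- in percentages every species weighs as the starting complex in it: one idle adduct or side product B counts as two
- for complex with three exchanged the idle adduct is counted in
- what was read earlier has a scatter of 0.5 percentage points, one standard deviation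
- steps thought possible: starting complex + incoming ligand -> leaving ligand + complex with one exchanged; complex with one exchanged + incoming ligand -> leaving ligand + complex with two exchanged; complex with two exchanged + incoming ligand -> leaving ligand + complex with three exchanged; leaving ligand + complex with three exchanged -> side product A; starting complex + complex with three exchanged <-> idle adduct; starting complex + complex with two exchanged -> side product B
- in an amount of complex with three exchanged, one idle adduct counts as one complex with three exchanged

Its slope at the start is zero, since the road to it passes through the complex with one exchanged. Eta then reads a flat top, 6.4% at 8.00 min and 6.4% at 20.0 min. Each of the two steps takes incoming ligand, so I scale that top by the charge ratio twice over: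

top in spring = 6.4% × 0.833 × 0.833 = 4.44%

Past the knee I take the loss into side product B, a pseudo-first-order fall while starting complex stays nearly level. Eta drops to 2.3% at 40.0 min. With a scatter of 0.5 percentage points, this reads as 0.0512 min⁻¹, the logarithmic fall per minute, which I call the fading rate. Its half-life is 13.5 min. The curve then runs towards zero:

y = 4.44% × exp(−0.0512 min⁻¹ × (80 min − 20.0 min)) = 0.206%

In spring the ligand charge is half of the starting complex, so I expect starting complex to lead. Epsilon fades far slower than eta, at 0.00276 min⁻¹, so I scale its last reading by the charge ratio twice over and put the complex with two exchanged in autumn near 16.7%. Neither earlier run reads the complex with one exchanged, so naming the complex with two exchanged first in autumn is my judgement and not a result of this reckoning.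

The forecast gives starting complex for spring, complex with one exchanged for autumn ("so one-exchanged dominates") and 0.3%, so it differs from my reckoning on autumn and on the number.

The flask gives starting complex for spring at 51.6%, complex with two exchanged for autumn at 19.7%, and 0.169%.

    starting complex + incoming ligand → leaving ligand + complex with one exchanged (k = 0.200 M⁻¹ s⁻¹)
    complex with one exchanged + incoming ligand → leaving ligand + complex with two exchanged (k = 0.390 M⁻¹ s⁻¹)
    complex with two exchanged + incoming ligand → leaving ligand + complex with three exchanged (k = 0.110 M⁻¹ s⁻¹)
    leaving ligand + complex with three exchanged → side product A (k = 0.360 M⁻¹ s⁻¹)
    starting complex + complex with three exchanged ⇌ idle adduct, settled at all times (K = 160 M⁻¹)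
    starting complex + complex with two exchanged → side product B (k = 0.200 M⁻¹ s⁻¹)

In spring the half-life of the complex with two exchanged by its step into side product B, 7.1 min at 4.31 min, is short against the 80 min. From 1.80% at 40.0 min to the end it fades at 0.0591 min⁻¹, against my 0.0512 min⁻¹. Now take spring stopped at 20 min: my fading rate, carried back from 1.80%, gives 5.01%, and that flask holds 4.62%.

Readings and results come from a simulation with made-up constants; noise was put on by code.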